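**Plan**

- Retrosynthesis: first the eleven benzyl groups, then the interflavan C4–C8 bond, then the C4–CH2 bond of the lower unit (both C4 bonds come from one 4-hydroxyflavan electrophile). In that monomer, O1–C8a and C2–C3 are cut together, back to a 2-fluoroaryl benzyloxymethyl ketone and 3,4-bis(benzyloxy)benzaldehyde.
- Forward: rings A and B are bought as benzene derivatives. Ring C (O1, C2, C3, C4, C4a, C8a) is closed in one aldol/SNAr annulation, the aldol making C2–C3 and the fluoride displacement making O1–C8a. The C4 ketone is then reduced and ionized twice, first to take the acetate chain, then to join a second copy of the monomer to C8. Hydrogenolysis ends the route.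
- Enabling feature: C4 lies between C3 and ring A and must carry a carbon substituent in both halves of the target. A carbonyl at C4 therefore acidifies C3–H, activates the C8a–F bond ortho to it, and later becomes the C4 leaving group.
- Stereochemistry: C2 and C3 come from a reagent-controlled syn boron aldol (isopinocampheyl ligands), kept through the SNAr closure with retention at C2 (2,3-cis). C4 of both units comes from attack on the planar C4 cation anti to the 3-benzyloxy and 2-aryl groups (3,4-trans).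

Key step: step 3

Assumption: the (Z)-enol borinate made with (−)-Ipc2BOTf (ligands from (+)-α-pinene) is taken to attack the Si face of the aldehyde, the sense known for the corresponding allylborane; should the sense be the opposite, the reagent from (−)-α-pinene is used and nothing else changes.

**Route**

Step 1
Reactants: 1 1,3,5-trifluorobenzene; 2 benzyl alcohol
Product: 3 1,3-bis(benzyloxy)-5-fluorobenzene
Conditions: 2 (2.1 equiv in all), NaH (2.2 equiv), NMP, 0 to 90 °C
Reagents that add atoms: benzyl alcohol (second equivalent of 2), OCc1ccccc1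
Why: Twofold nucleophilic aromatic substitution (SNAr) of sodium benzyloxide on the polyfluoroarene, one equivalent of 2 for each of the two fluorines replaced; each alkoxy group introduced slows the next substitution, so the reaction should stop cleanly after two fluorines are replaced.

Step 2
Reactants: 3 1,3-bis(benzyloxy)-5-fluorobenzene; 4 2-(benzyloxy)-N-methoxy-N-methylacetamide
Product: 7 2-(benzyloxy)-1-[2,4-bis(benzyloxy)-6-fluorophenyl]ethan-1-one, via aryllithium 5 (not isolated), via tetrahedral adduct 6 (not isolated)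
Conditions: n-BuLi, THF, −78 °C; then 4, −78 °C; aq NH4Cl
Reagents that add atoms: none
Why: Directed ortho-lithiation followed by Weinreb ketone synthesis; fluorine is the stronger acidifying ortho substituent, so deprotonation is expected at the position flanked by F and a benzyloxy group, the chelated adduct 6 prevents over-addition, and −78 °C keeps the ortho-fluoroaryllithium from losing LiF.

Step 3
Reactants: 7 2-(benzyloxy)-1-[2,4-bis(benzyloxy)-6-fluorophenyl]ethan-1-one; 8 3,4-bis(benzyloxy)benzaldehyde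
Product: 12 (2R,3S)-3,5,7-tris(benzyloxy)-2-[3,4-bis(benzyloxy)phenyl]-2,3-dihydro-4H-chromen-4-one, via enol borinate 9 (not isolated), via boron aldolate 10 (not isolated), via ammonium alkoxide 11 (not isolated)
Conditions: (−)-Ipc2BH, TfOH, hexane, rt; then 7, i-Pr2NEt, CH2Cl2, −78 °C; 8, −78 °C; Bu4NF (0.2 equiv), THF, −78 to 0 °C
Reagents that add atoms: none
Why: Proposed new method: amine-assisted enolization of 7 with the boron triflate gives the (Z)-enol borinate 9, which adds to 8 through a closed chair (Zimmerman–Traxler) transition state to the syn boron aldolate 10; fluoride then takes boron off the C2 oxygen, and the freed alkoxide 11 displaces the ring A fluorine ortho to the C4 carbonyl by addition–elimination (SNAr), the fluoride set free carrying the chain on. The closest known reaction types are the syn aldol reaction of (Z)-enol diisopinocampheylborinates of ethyl ketones and the alkoxide SNAr closure of ring C of flavans and chromones onto an ortho-fluorinated ring A, here run in one flask on an α-benzyloxy ketone. Ring C (O1, C2, C3, C4, C4a, C8a) closes by attack of O1 on the sp2 carbon C8a, 6-endo-trig with respect to the C4a–C8a π bond that is conjugated with the C4 carbonyl, which takes up the Meisenheimer charge before fluoride leaves and ring A is restored. C3 is set relative to C2 by the Z enolate geometry in the chair (syn, which is 2,3-cis after closure with retention at C2), and the absolute sense (2R) by the isopinocampheyl ligands, which leave the Si face of the aldehyde open. The step needs the kinetic syn adduct to reach the ring without retro-aldol cleavage or epimerization at C3: the boron aldol is irreversible at −78 °C, the alkoxide is released only by the weakly basic fluoride in the presence of the ammonium triflate buffer, and it should be consumed at once by the intramolecular substitution.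

Step 4
Reactants: 12 (2R,3S)-3,5,7-tris(benzyloxy)-2-[3,4-bis(benzyloxy)phenyl]-2,3-dihydro-4H-chromen-4-one
Product: 13 (2R,3R,4R)-3,5,7-tris(benzyloxy)-2-[3,4-bis(benzyloxy)phenyl]-3,4-dihydro-2H-chromen-4-ol
Conditions: NaBH4, CeCl3·7H2O, MeOH/THF, −40 °C
Reagents that add atoms: none
Why: Luche reduction of the aryl ketone under nearly neutral conditions, so the enolizable C3 centre should not epimerize; hydride is expected to add anti to the pseudo-axial 3-benzyloxy group (3,4-cis alcohol), and the C4 configuration is of no consequence because C4 becomes planar in steps 6 and 7.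

Step 5
Reactants: 14 benzyl acetate
Product: 16 1-(benzyloxy)-1-(tert-butyldimethylsilyloxy)ethene, via lithium enolate 15 (not isolated)
Conditions: LiN(i-Pr)2, THF, −78 °C; then t-BuMe2SiCl, DMPU, −78 °C to rt
Reagents that add atoms: tert-butyldimethylsilyl chloride, CC(C)(C)[Si](C)(C)Cl
Why: Kinetic ester enolization and O-silylation (standard silyl ketene acetal formation); the benzyl ester is chosen so that the acid is unmasked in the final hydrogenolysis.

Step 6
Reactants: 13 (2R,3R,4R)-3,5,7-tris(benzyloxy)-2-[3,4-bis(benzyloxy)phenyl]-3,4-dihydro-2H-chromen-4-ol; 16 1-(benzyloxy)-1-(tert-butyldimethylsilyloxy)ethene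
Product: 17 benzyl 2-[(2R,3R,4S)-3,5,7-tris(benzyloxy)-2-[3,4-bis(benzyloxy)phenyl]-3,4-dihydro-2H-chromen-4-yl]acetate
Conditions: Me3SiOTf (0.1 equiv), CH2Cl2, 4 Å sieves, −78 °C (3 equiv of 16)
Reagents that add atoms: none
Why: Lewis-acid ionization of the benzylic 4-hydroxyl gives a C4 cation stabilized by the 5- and 7-oxygens of ring A, which the silyl ketene acetal captures (Mukaiyama-type alkylation, the reaction type used for C4 substitution of 4-oxygenated flavans by allylsilanes and enol silanes); attack anti to the 3-benzyloxy and 2-aryl groups sets 4S (3,4-trans), and the much more nucleophilic ketene acetal in excess should outrun self-condensation through C8.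

Step 7
Reactants: 17 benzyl 2-[(2R,3R,4S)-3,5,7-tris(benzyloxy)-2-[3,4-bis(benzyloxy)phenyl]-3,4-dihydro-2H-chromen-4-yl]acetate; 13 (2R,3R,4R)-3,5,7-tris(benzyloxy)-2-[3,4-bis(benzyloxy)phenyl]-3,4-dihydro-2H-chromen-4-ol
Product: 18 benzyl 2-[(2R,3R,4S)-3,5,7-tris(benzyloxy)-2-[3,4-bis(benzyloxy)phenyl]-8-[(2R,3R,4R)-3,5,7-tris(benzyloxy)-2-[3,4-bis(benzyloxy)phenyl]-3,4-dihydro-2H-chromen-4-yl]-3,4-dihydro-2H-chromen-4-yl]acetate
Conditions: Me3SiOTf (0.1 equiv), CH2Cl2, 4 Å sieves, −78 to −40 °C (2.5 equiv of 17, slow addition of 13)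
Reagents that add atoms: none
Why: Friedel–Crafts-type flavan C4-to-C8 coupling, the established way to benzylated 4→8 procyanidins; C8 is the most nucleophilic position of the 5,7-bis(benzyloxy) ring A, the cation is again attacked anti to the 3-benzyloxy and 2-aryl groups (4R in the upper unit), and the excess of 17 should suppress self-condensation of 13.

Step 8
Reactants: 18 benzyl 2-[(2R,3R,4S)-3,5,7-tris(benzyloxy)-2-[3,4-bis(benzyloxy)phenyl]-8-[(2R,3R,4R)-3,5,7-tris(benzyloxy)-2-[3,4-bis(benzyloxy)phenyl]-3,4-dihydro-2H-chromen-4-yl]-3,4-dihydro-2H-chromen-4-yl]acetate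
Product: 19 2-[(2R,3R,4S)-2-(3,4-dihydroxyphenyl)-8-[(2R,3R,4R)-2-(3,4-dihydroxyphenyl)-3,5,7-trihydroxy-3,4-dihydro-2H-chromen-4-yl]-3,5,7-trihydroxy-3,4-dihydro-2H-chromen-4-yl]acetic acid
Conditions: H2 (1 atm), Pd(OH)2/C, THF/MeOH/H2O, rt
Reagents that add atoms: none
Why: Hydrogenolysis of ten benzyl ethers and the benzyl ester, standard for benzylated procyanidins; under neutral conditions the interflavan bond and the stereocentres should stay untouched.

**Compound list**

1 | 1,3,5-trifluorobenzene | Fc1cc(F)cc(F)c1 | starting material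
2 | benzyl alcohol | OCc1ccccc1 | starting material
3 | 1,3-bis(benzyloxy)-5-fluorobenzene | Fc1cc(OCc2ccccc2)cc(OCc2ccccc2)c1 | intermediate
4 | 2-(benzyloxy)-N-methoxy-N-methylacetamide | CON(C)C(=O)COCc1ccccc1 | starting material
5 | [2,4-bis(benzyloxy)-6-fluorophenyl]lithium (aryllithium, not isolated) | [Li]c1c(F)cc(OCc2ccccc2)cc1OCc1ccccc1 | intermediate
6 | lithium 2-(benzyloxy)-1-[2,4-bis(benzyloxy)-6-fluorophenyl]-1-[methoxy(methyl)amino]ethan-1-olate (tetrahedral adduct, not isolated) | [Li]OC(COCc1ccccc1)(N(C)OC)c1c(F)cc(OCc2ccccc2)cc1OCc1ccccc1 | intermediate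
7 | 2-(benzyloxy)-1-[2,4-bis(benzyloxy)-6-fluorophenyl]ethan-1-one | O=C(COCc1ccccc1)c1c(F)cc(OCc2ccccc2)cc1OCc1ccccc1 | intermediate
8 | 3,4-bis(benzyloxy)benzaldehyde | O=Cc1ccc(OCc2ccccc2)c(OCc2ccccc2)c1 | starting material
9 | (Z)-2-(benzyloxy)-1-[2,4-bis(benzyloxy)-6-fluorophenyl]ethenyl diisopinocampheylborinate (enol borinate, not isolated) | C(c1ccccc1)O/C=C(\OB([C@@H]1C[C@@H]2C[C@H]([C@H]1C)C2(C)C)[C@@H]1C[C@@H]2C[C@H]([C@H]1C)C2(C)C)c1c(F)cc(OCc2ccccc2)cc1OCc1ccccc1 | intermediate
10 | O-diisopinocampheylboryl derivative of (2S,3R)-2-(benzyloxy)-1-[2,4-bis(benzyloxy)-6-fluorophenyl]-3-[3,4-bis(benzyloxy)phenyl]-3-hydroxypropan-1-one (syn boron aldolate, not isolated) | O=C(c1c(F)cc(OCc2ccccc2)cc1OCc1ccccc1)[C@@H](OCc1ccccc1)[C@H](OB([C@@H]1C[C@@H]2C[C@H]([C@H]1C)C2(C)C)[C@@H]1C[C@@H]2C[C@H]([C@H]1C)C2(C)C)c1ccc(OCc2ccccc2)c(OCc2ccccc2)c1 | intermediate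
11 | tetrabutylammonium (1R,2S)-2-(benzyloxy)-3-[2,4-bis(benzyloxy)-6-fluorophenyl]-1-[3,4-bis(benzyloxy)phenyl]-3-oxopropan-1-olate (ammonium alkoxide, not isolated) | O=C(c1c(F)cc(OCc2ccccc2)cc1OCc1ccccc1)[C@@H](OCc1ccccc1)[C@H]([O-])c1ccc(OCc2ccccc2)c(OCc2ccccc2)c1.CCCC[N+](CCCC)(CCCC)CCCC | intermediate
12 | (2R,3S)-3,5,7-tris(benzyloxy)-2-[3,4-bis(benzyloxy)phenyl]-2,3-dihydro-4H-chromen-4-one (2,3-cis) | O=C1c2c(OCc3ccccc3)cc(OCc3ccccc3)cc2O[C@H](c2ccc(OCc3ccccc3)c(OCc3ccccc3)c2)[C@@H]1OCc1ccccc1 | intermediate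
13 | (2R,3R,4R)-3,5,7-tris(benzyloxy)-2-[3,4-bis(benzyloxy)phenyl]-3,4-dihydro-2H-chromen-4-ol (all-cis) | O[C@@H]1c2c(OCc3ccccc3)cc(OCc3ccccc3)cc2O[C@H](c2ccc(OCc3ccccc3)c(OCc3ccccc3)c2)[C@@H]1OCc1ccccc1 | intermediate
14 | benzyl acetate | CC(=O)OCc1ccccc1 | starting material
15 | lithium 1-(benzyloxy)ethen-1-olate (lithium enolate, not isolated) | [Li]OC(=C)OCc1ccccc1 | intermediate
16 | 1-(benzyloxy)-1-(tert-butyldimethylsilyloxy)ethene | C=C(OCc1ccccc1)O[Si](C)(C)C(C)(C)C | intermediate
17 | benzyl 2-[(2R,3R,4S)-3,5,7-tris(benzyloxy)-2-[3,4-bis(benzyloxy)phenyl]-3,4-dihydro-2H-chromen-4-yl]acetate | O=C(OCc1ccccc1)C[C@H]1c2c(OCc3ccccc3)cc(OCc3ccccc3)cc2O[C@H](c2ccc(OCc3ccccc3)c(OCc3ccccc3)c2)[C@@H]1OCc1ccccc1 | intermediate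
18 | benzyl 2-[(2R,3R,4S)-3,5,7-tris(benzyloxy)-2-[3,4-bis(benzyloxy)phenyl]-8-[(2R,3R,4R)-3,5,7-tris(benzyloxy)-2-[3,4-bis(benzyloxy)phenyl]-3,4-dihydro-2H-chromen-4-yl]-3,4-dihydro-2H-chromen-4-yl]acetate | O=C(OCc1ccccc1)C[C@H]1c2c(OCc3ccccc3)cc(OCc3ccccc3)c([C@H]3c4c(OCc5ccccc5)cc(OCc5ccccc5)cc4O[C@H](c4ccc(OCc5ccccc5)c(OCc5ccccc5)c4)[C@@H]3OCc3ccccc3)c2O[C@H](c2ccc(OCc3ccccc3)c(OCc3ccccc3)c2)[C@@H]1OCc1ccccc1 | intermediate
19 | 2-[(2R,3R,4S)-2-(3,4-dihydroxyphenyl)-8-[(2R,3R,4R)-2-(3,4-dihydroxyphenyl)-3,5,7-trihydroxy-3,4-dihydro-2H-chromen-4-yl]-3,5,7-trihydroxy-3,4-dihydro-2H-chromen-4-yl]acetic acid (CNP0190976.1) | O=C(O)C[C@H]1c2c(O)cc(O)c([C@H]3c4c(O)cc(O)cc4O[C@H](c4ccc(O)c(O)c4)[C@@H]3O)c2O[C@H](c2ccc(O)c(O)c2)[C@@H]1O | target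

**Step count and risks**

Total steps: 8. Longest linear sequence: 7 (steps 1, 2, 3, 4, 6, 7, 8).

Steps most likely to fail:

1. Step 3. The isopinocampheyl ligands may discriminate poorly between the aldehyde faces on this hindered, twisted aryl ketone, and the freed alkoxide may undergo retro-aldol cleavage or C3 epimerization before the ring closes, which would erode the syn (2,3-cis) relationship. The fallback uses known chemistry only, sets out from 8 (with 5 made from 3 as in step 2) and comes back at 12. Commercial (S)-4-benzyloxazolidin-2-one is N-acylated (n-BuLi, benzyloxyacetyl chloride, THF, −78 °C) to (S)-4-benzyl-3-[(benzyloxy)acetyl]oxazolidin-2-one F1. Its (Z)-boron enolate (n-Bu2BOTf, Et3N, CH2Cl2, −78 to 0 °C) adds to 8 in an Evans syn-aldol reaction to give (S)-4-benzyl-3-[(2S,3R)-2-(benzyloxy)-3-[3,4-bis(benzyloxy)phenyl]-3-hydroxypropanoyl]oxazolidin-2-one F2. Transamidation (MeONHMe·HCl, AlMe3, CH2Cl2) gives (2S,3R)-2-(benzyloxy)-3-[3,4-bis(benzyloxy)phenyl]-3-hydroxy-N-methoxy-N-methylpropanamide F3. An excess of aryllithium 5 (THF, −78 °C) then gives (2S,3R)-2-(benzyloxy)-1-[2,4-bis(benzyloxy)-6-fluorophenyl]-3-[3,4-bis(benzyloxy)phenyl]-3-hydroxypropan-1-one F4, and Cs2CO3 in DMF at 0 °C closes ring C by SNAr to give 12.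

2. Step 7. The cation from 13 may be trapped by C8 of a second molecule of 13 (self-condensation) instead of by 17, and some attack may occur through C6 of 17. The fallback sets out from 13 and comes back at 19. NBS (CH2Cl2, −20 °C) brominates the most nucleophilic position C8 to give (2R,3R,4R)-3,5,7-tris(benzyloxy)-2-[3,4-bis(benzyloxy)phenyl]-8-bromo-3,4-dihydro-2H-chromen-4-ol F5, an electrophile that cannot attack itself. Coupling with a slight excess of 17 (Me3SiOTf, CH2Cl2, −78 °C) gives the 8-bromo analogue of 18 (bromine on C8 of the upper unit) F6. Hydrogenolysis with H2, Pd(OH)2/C and Et3N removes the bromine together with all benzyl groups and gives 19.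

3. Step 2. Deprotonation may occur at the ring position between the two benzyloxy groups or at a benzylic CH2, and the ortho-fluoroaryllithium may lose LiF to an aryne on warming. The fallback sets out from 3 and comes back at 5. Electrophilic bromination (NBS, MeCN, 0 °C), expected para to one benzyloxy group and ortho to fluorine, gives 1,5-bis(benzyloxy)-2-bromo-3-fluorobenzene F7. Bromine–lithium exchange (n-BuLi, THF, −78 °C) then generates 5 regiospecifically, which is acylated with 4 as before.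

**Further compounds**

F1 | step 3 | (S)-4-benzyl-3-[(benzyloxy)acetyl]oxazolidin-2-one | O=C(COCc1ccccc1)N1C(=O)OC[C@@H]1Cc1ccccc1
F2 | step 3 | (S)-4-benzyl-3-[(2S,3R)-2-(benzyloxy)-3-[3,4-bis(benzyloxy)phenyl]-3-hydroxypropanoyl]oxazolidin-2-one | O=C([C@@H](OCc1ccccc1)[C@H](O)c1ccc(OCc2ccccc2)c(OCc2ccccc2)c1)N1C(=O)OC[C@@H]1Cc1ccccc1
F3 | step 3 | (2S,3R)-2-(benzyloxy)-3-[3,4-bis(benzyloxy)phenyl]-3-hydroxy-N-methoxy-N-methylpropanamide | CON(C)C(=O)[C@@H](OCc1ccccc1)[C@H](O)c1ccc(OCc2ccccc2)c(OCc2ccccc2)c1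
F4 | step 3 | (2S,3R)-2-(benzyloxy)-1-[2,4-bis(benzyloxy)-6-fluorophenyl]-3-[3,4-bis(benzyloxy)phenyl]-3-hydroxypropan-1-one | O=C(c1c(F)cc(OCc2ccccc2)cc1OCc1ccccc1)[C@@H](OCc1ccccc1)[C@H](O)c1ccc(OCc2ccccc2)c(OCc2ccccc2)c1
F5 | step 7 | (2R,3R,4R)-3,5,7-tris(benzyloxy)-2-[3,4-bis(benzyloxy)phenyl]-8-bromo-3,4-dihydro-2H-chromen-4-ol | O[C@@H]1c2c(OCc3ccccc3)cc(OCc3ccccc3)c(Br)c2O[C@H](c2ccc(OCc3ccccc3)c(OCc3ccccc3)c2)[C@@H]1OCc1ccccc1
F6 | step 7 | benzyl 2-[(2R,3R,4S)-3,5,7-tris(benzyloxy)-2-[3,4-bis(benzyloxy)phenyl]-8-[(2R,3R,4S)-3,5,7-tris(benzyloxy)-2-[3,4-bis(benzyloxy)phenyl]-8-bromo-3,4-dihydro-2H-chromen-4-yl]-3,4-dihydro-2H-chromen-4-yl]acetate | O=C(OCc1ccccc1)C[C@H]1c2c(OCc3ccccc3)cc(OCc3ccccc3)c([C@H]3c4c(OCc5ccccc5)cc(OCc5ccccc5)c(Br)c4O[C@H](c4ccc(OCc5ccccc5)c(OCc5ccccc5)c4)[C@@H]3OCc3ccccc3)c2O[C@H](c2ccc(OCc3ccccc3)c(OCc3ccccc3)c2)[C@@H]1OCc1ccccc1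
F7 | step 2 | 1,5-bis(benzyloxy)-2-bromo-3-fluorobenzene | Brc1c(F)cc(OCc2ccccc2)cc1OCc1ccccc1
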